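The protic impurity was the reagent I looked at first. Larch, charged like spring, gave 18.9% target at 10.0 s, while elm, with 0.40 M of impurity instead of 0.20 M, gave 7.7% at that time, less.

| flask | starting material | second substrate | protic impurity | enzyme | remark | time |
|---|---|---|---|---|---|---|
| larch | 0.20 M | 0.26 M | 0.20 M | 0.13 mM | run made earlier |  |
| cedar | 0.20 M | 0.13 M | 0.20 M | 0.13 mM | run made earlier |  |
| alder | 0.20 M | 0.52 M | 0.20 M | 0.13 mM | run made earlier |  |
| elm | 0.20 M | 0.26 M | 0.40 M | 0.13 mM | run made earlier |  |
| summer | 0.20 M | 0.260 M (in portions, 4, over 1.5 min) | 0.200 M | 0.13 mM | first portion at the start, last at 1.5 min | 2.0 min |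
| spring | 0.20 M | 0.260 M | 0.200 M | 0.13 mM | everything together at the start | 2.0 min |
| midnight | 0.20 M (fed, over 1.5 min) | 0.260 M | 0.200 M | 0.13 mM | all else is in the flask from the start; the feed brings no volume worth counting | 2.0 min |
| noon | 0.20 M | 0.260 M (fed, over 1.5 min) | 0.200 M | 0.13 mM | all else is in the flask from the start; the feed brings no volume worth counting | 2.0 min |

| run | time / s | target / % |
|---|---|---|
| larch | 10.0 | 18.9 |
| larch | 15.0 | 18.2 |
| larch | 25.0 | 16.9 |
| larch | 40.0 | 15.6 |
| larch | 60.0 | 14.1 |
| larch | 80.0 | 13.5 |
| cedar | 10.0 | 14.5 |
| cedar | 12.0 | 14.5 |
| cedar | 20.0 | 13.9 |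
| cedar | 40.0 | 11.7 |
| cedar | 60.0 | 11.1 |
| cedar | 90.0 | 10.7 |
| alder | 15.0 | 20.9 |
| alder | 30.0 | 18.4 |
| alder | 50.0 | 16.4 |
| alder | 60.0 | 15.6 |
| alder | 80.0 | 14.8 |
| alder | 90.0 | 15.1 |
| elm | 10.0 | 7.7 |
| elm | 25.0 | 6.5 |
| elm | 40.0 | 5.6 |
| elm | 60.0 | 5.3 |
| elm | 90.0 | 5.7 |

(each reading ± 0.3 percentage points)



- which flask leads in amount of target, in percent of the starting material charged ("all alike" within 1.5 percentage points) (summer / spring / midnight / noon / all alike)
- how much target is there at the end, in percent of the starting material charged: summer
- how much target is there at the end, in percent of the starting material charged: spring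
- how much target is there at the end, in percent of the starting material charged: midnight
- how much target is there at the end, in percent of the starting material charged: noon

I supposed that the impurity destroys starting material one for one, so I reckoned 100% as the toll, the share of the starting material that the impurity charge can destroy. If the impurity won every meeting, the toll would be paid in full and target would stand at 0%. If the enzyme won every meeting, target could reach 100%, since second substrate is charged at 130% of the starting material. Larch lay between, nearer the first extreme, and its target sagged slowly to 13.5% at 80.0 s.

The recipes keep this toll and change who meets whom. Spring repeats larch, so I committed to a little under that last reading. Cedar, with half the second substrate, gave 14.5% at 10.0 s, less than larch. So I put summer, whose first portion is a quarter of the charge of second substrate, below spring, and noon, which starts without second substrate, below summer. Midnight keeps the full second substrate from the start, and I put it at or somewhat above spring.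

The forecast named midnight as leader, with 13.6% there, 13% in spring, 7.8% in summer and 3.7% in noon, holding that “Spring equals larch”.

The simulation put midnight first with 15.9%, then spring with 12.7%, summer with 7.46% and noon with 3.61%.

    starting material + enzyme ⇌ starting complex (K = 10.0 M⁻¹, k = 1900 M⁻¹ s⁻¹)
    second substrate + starting complex ⇌ ternary complex (K = 1.60 M⁻¹, k = 5100 M⁻¹ s⁻¹)
    ternary complex → enzyme + target (k = 1900 s⁻¹)
    target ⇌ isomer of the product (K = 0.670, k = 0.0120 s⁻¹)
    starting material + protic impurity → quenched substrate (k = 5.20 M⁻¹ s⁻¹)

Of the toll of 100%, noon paid 94.1% as quenched substrate, spring 79.2% and midnight 76.3%. In noon, quenching reached half its turnover by 0.858 s, whereas second substrate joining the starting complex reached that point at 0.178 min, later. In midnight, starting material averaged 0.00294 M over the first 1.5 min, far less than its charge, and the flask ended with 7.78% isomer of the product beside its target.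

Take noon with 0.50 M of starting material: the toll falls to 40.0%, leaving 60.0% beyond the impurity's reach, but second substrate, now the limiting reagent on the enzyme's route, covers 52.0% of the starting material. That flask ended with impurity at 0% and second substrate at 1.08% of their own charges and, in percent of the starting material charged, with 40.0% quenched substrate and 34.6% target beside 16.8% isomer of the product.

(All runs stem from a simulated flask on assumed constants, and the scatter is random.)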